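**Plan**
1. Retrosynthesis: (i) quinone ring B ← hydroquinone diacetate; (ii) the C3–H stereocentre ← the C3=C4 alkene of an isoflav-3-ene; (iii) the C2–C3 bond of pyran ring C is cut while C2 is reconnected to the oxygen on C8, which turns ring C plus the 8-OH into a 1,3-benzodioxole carrying an (E)-styryl arm; (iv) the stilbene C=C ← Horner–Wadsworth–Emmons olefination.
2. Enabling feature: C2 is a CH2 on O1, and O1 (on C8a) sits ortho to the free hydroxyl on C8, so O1–CH2 and O8–H are the two halves of a methylenedioxy acetal. The C3=C4 alkene is conjugated to ring A (7-OMe para and O1 ortho to C4a), which makes C3 the nucleophilic alkene carbon.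
3. Forward: ring A is built as benzodioxole aldehyde 4 and joined to ring B (aldehyde 8) as stilbene 10. Ring B is oxidised to the quinone while both ring A oxygens are locked in the dioxole, then parked as diacetate 13.
4. Key event: BCl3 unzips the five-membered dioxole ring into the six-membered pyran ring (C2–C3 formed, 8-OH freed, no protecting group on O8 at any stage) to give isoflav-3-ene 16.
5. Stereochemistry: the single stereocentre (3S) comes from iridium-catalysed asymmetric hydrogenation of the C3=C4 alkene of 16 in step 10 and is not touched afterwards.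
6. End game: methanolysis of the two acetates and oxidation of the hydroquinone to the quinone.

Key step: step 9

Remark: chroman numbering (O1, C2, C3, C4, C4a, C5 to C8, C8a) is used for all intermediates; the configuration of the target works out as 3S (C2 > C1' > C4 > H).

**Route**

Step 1
Reactants: 1 2-hydroxy-4,5-dimethoxybenzaldehyde
Product: 2 3-bromo-2-hydroxy-4,5-dimethoxybenzaldehyde
Conditions: NBS (1.05 equiv), MeCN, 0 °C to rt
Reagents that add atoms: N-bromosuccinimide, O=C1CCC(=O)N1Br
Why: Electrophilic aromatic bromination should go to C3, the only free position ortho or para to the phenol, which the 4-methoxy group activates further.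

Step 2
Reactants: 2 3-bromo-2-hydroxy-4,5-dimethoxybenzaldehyde
Product: 3 2,3-dihydroxy-4,5-dimethoxybenzaldehyde
Conditions: NaOH (aq), Cu powder (cat.), reflux, N2; then HCl (aq)
Reagents that add atoms: sodium hydroxide, [Na+].[OH-]
Why: Copper-mediated Ullmann-type hydroxylation of an aryl bromide ortho to a phenoxide, the reaction type that converts 5-bromovanillin into 5-hydroxyvanillin; the phenoxide shields the aldehyde from Cannizzaro disproportionation.

Step 3
Reactants: 3 2,3-dihydroxy-4,5-dimethoxybenzaldehyde
Product: 4 6,7-dimethoxy-1,3-benzodioxole-4-carbaldehyde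
Conditions: CH2Br2, Cs2CO3, DMF, 90 °C
Reagents that add atoms: dibromomethane, BrCBr
Why: Double Williamson alkylation of a catechol gives the methylenedioxy ring, which protects both ring A oxygens and already holds the future C2.

Step 4
Reactants: 4 6,7-dimethoxy-1,3-benzodioxole-4-carbaldehyde
Product: 5 (6,7-dimethoxy-1,3-benzodioxol-4-yl)methanol
Conditions: NaBH4, MeOH–THF, 0 °C
Reagents that add atoms: none
Why: Borohydride reduction of an aryl aldehyde to the benzylic alcohol.

Step 5
Reactants: 5 (6,7-dimethoxy-1,3-benzodioxol-4-yl)methanol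
Product: 7 diethyl [(6,7-dimethoxy-1,3-benzodioxol-4-yl)methyl]phosphonate, via benzyl diethyl phosphite 6 (not isolated)
Conditions: P(OEt)3 (3 equiv), ZnI2 (1.5 equiv), toluene, reflux
Reagents that add atoms: triethyl phosphite, CCOP(OCC)OCC
Why: Zinc-iodide-mediated conversion of an electron-rich benzylic alcohol into its phosphonate, by transesterification to the benzyl phosphite followed by an Arbuzov-type rearrangement.

Step 6
Reactants: 7 diethyl [(6,7-dimethoxy-1,3-benzodioxol-4-yl)methyl]phosphonate; 8 3-hydroxy-4,5-dimethoxybenzaldehyde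
Product: 10 5-[(E)-2-(6,7-dimethoxy-1,3-benzodioxol-4-yl)ethenyl]-2,3-dimethoxyphenol, via potassium phosphonate carbanion 9 (not isolated)
Conditions: KOtBu (2.3 equiv), DMF–THF, 0 °C to rt
Reagents that add atoms: none
Why: Horner–Wadsworth–Emmons olefination of a benzylic phosphonate with an aryl aldehyde should give the (E)-stilbene; the extra equivalent of base carries the phenol of 8 through as its phenoxide.

Step 7
Reactants: 10 5-[(E)-2-(6,7-dimethoxy-1,3-benzodioxol-4-yl)ethenyl]-2,3-dimethoxyphenol
Product: 11 5-[(E)-2-(6,7-dimethoxy-1,3-benzodioxol-4-yl)ethenyl]-2,3-dimethoxy-1,4-benzoquinone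
Conditions: (KSO3)2NO (2.2 equiv), KH2PO4 buffer, acetone–H2O, 0 °C to rt
Reagents that add atoms: potassium nitrosodisulfonate, [K+].[K+].[O]N(S(=O)(=O)[O-])S(=O)(=O)[O-]
Why: Teuber oxidation turns a phenol with a free para position into the para-quinone; ring A cannot compete because both of its phenolic oxygens are tied up in the dioxole.

Step 8
Reactants: 11 5-[(E)-2-(6,7-dimethoxy-1,3-benzodioxol-4-yl)ethenyl]-2,3-dimethoxy-1,4-benzoquinone
Product: 13 2-[(E)-2-(6,7-dimethoxy-1,3-benzodioxol-4-yl)ethenyl]-5,6-dimethoxy-1,4-phenylene diacetate, via hydroquinone 12 (not isolated)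
Conditions: Zn dust, Ac2O, pyridine, rt
Reagents that add atoms: acetic anhydride, CC(=O)OC(C)=O
Why: Reductive acetylation (zinc reduces the quinone, the hydroquinone is trapped as its diacetate) parks ring B in a form that should be inert to BCl3 and to hydrogenation and that makes ring B too electron-poor to support 5-exo closure in step 9.

Step 9
Reactants: 13 2-[(E)-2-(6,7-dimethoxy-1,3-benzodioxol-4-yl)ethenyl]-5,6-dimethoxy-1,4-phenylene diacetate
Product: 16 2-(8-hydroxy-6,7-dimethoxy-2H-chromen-3-yl)-5,6-dimethoxy-1,4-phenylene diacetate, via chloromethyl ether dichloroborinate 14 (not isolated), via 4-chloroisoflavan dichloroborinate 15 (not isolated)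
Conditions: BCl3 (4 equiv), CH2Cl2, –78 to 0 °C; then i-Pr2NEt, –78 °C to rt; aq. NaHCO3
Reagents that add atoms: none
Why: Proposed new method: BCl3 should bind the dioxole oxygen on C8, where the neighbouring 7-OMe oxygen can chelate boron, and cleave the O8–CH2 bond to the aryl chloromethyl ether 14, whose ionisation by excess BCl3 gives the aryloxymethyl cation on O1 that is attacked by C3 of the styrene to forge C2–C3; the resulting C4 cation collapses to chloride 15, the amine quench removes HCl across C3–C4 and the work-up frees the 8-OH. The closest known reaction types are the BCl3 cleavage of methylenedioxy groups in the presence of methyl ethers, which runs through such ArOCH2Cl intermediates, and Prins-type (oxa-Povarov) additions of aryloxymethyl cations to styrenes; what is new is the use of the acetal carbon of a benzodioxole as the electrophile. Pyran ring C closes in a 6-endo-trig cationic mode (equivalently a 6π closure of the 1-oxonia-triene C2=O1–C8a=C4a–C4=C3, with the ring B aryl group on the outside in the E-alkene) while the five-membered dioxole ring opens. No stereocentre survives the step, because C3 becomes sp2 again on loss of HCl; C3 is set in step 10. Two selectivities are needed: cleavage of O8–CH2 and not O1–CH2, secured by the O8/7-OMe chelate and by the fact that the opening is reversible while only the cation on O1 has a π-nucleophile within reach; and 6-endo in place of 5-exo attack, secured by the para 7-OMe and ortho O1 that stabilise positive charge at C4 whereas ring B, deactivated as its diacetate, cannot stabilise charge at C3.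

Step 10
Reactants: 16 2-(8-hydroxy-6,7-dimethoxy-2H-chromen-3-yl)-5,6-dimethoxy-1,4-phenylene diacetate
Product: 17 2-[(3S)-8-hydroxy-6,7-dimethoxy-3,4-dihydro-2H-chromen-3-yl]-5,6-dimethoxy-1,4-phenylene diacetate
Conditions: [Ir(cod)(L)]BArF (2 mol %; L = tert-butyl-PHOX, a chiral phosphine–oxazoline; BArF = tetrakis[3,5-bis(trifluoromethyl)phenyl]borate), H2 (50 bar), CH2Cl2, rt
Reagents that add atoms: none
Why: Iridium N,P-ligand catalysts perform the asymmetric hydrogenation of unfunctionalised trisubstituted aryl alkenes, 3-aryl-2H-chromenes included, with the face chosen by the ligand pocket; the ligand antipode that delivers the 3S product (checked on a small scale against the racemate) is used.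

Step 11
Reactants: 17 2-[(3S)-8-hydroxy-6,7-dimethoxy-3,4-dihydro-2H-chromen-3-yl]-5,6-dimethoxy-1,4-phenylene diacetate
Product: 19 5-[(3S)-8-hydroxy-6,7-dimethoxy-3,4-dihydro-2H-chromen-3-yl]-2,3-dimethoxy-1,4-benzoquinone (CNP0269725.1), via hydroquinone triol 18 (not isolated)
Conditions: HCl (1.25 M in MeOH), 40 °C, Ar; evaporate; then Ag2O, Et2O, rt
Reagents that add atoms: none
Why: Acid-catalysed methanolysis of the aryl acetates frees the hydroquinone, which Ag2O should oxidise to the quinone far more readily than it attacks the ring A monophenol; the C3 stereocentre has no acidic hydrogen and is not affected.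

**Compound list**
1 | 2-hydroxy-4,5-dimethoxybenzaldehyde | COc1cc(C=O)c(O)cc1OC | starting material
2 | 3-bromo-2-hydroxy-4,5-dimethoxybenzaldehyde | COc1cc(C=O)c(O)c(Br)c1OC | intermediate
3 | 2,3-dihydroxy-4,5-dimethoxybenzaldehyde | COc1cc(C=O)c(O)c(O)c1OC | intermediate
4 | 6,7-dimethoxy-1,3-benzodioxole-4-carbaldehyde | COc1cc(C=O)c2OCOc2c1OC | intermediate
5 | (6,7-dimethoxy-1,3-benzodioxol-4-yl)methanol | COc1cc(CO)c2OCOc2c1OC | intermediate
6 | (6,7-dimethoxy-1,3-benzodioxol-4-yl)methyl diethyl phosphite (not isolated) | COc1cc(COP(OCC)OCC)c2OCOc2c1OC | intermediate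
7 | diethyl [(6,7-dimethoxy-1,3-benzodioxol-4-yl)methyl]phosphonate | COc1cc(CP(=O)(OCC)OCC)c2OCOc2c1OC | intermediate
8 | 3-hydroxy-4,5-dimethoxybenzaldehyde | COc1cc(C=O)cc(O)c1OC | starting material
9 | potassium salt of the phosphonate carbanion of 7 (not isolated) | COc1cc([CH-]P(=O)(OCC)OCC)c2OCOc2c1OC.[K+] | intermediate
10 | 5-[(E)-2-(6,7-dimethoxy-1,3-benzodioxol-4-yl)ethenyl]-2,3-dimethoxyphenol | COc1cc(/C=C/c3cc(O)c(OC)c(OC)c3)c2OCOc2c1OC | intermediate
11 | 5-[(E)-2-(6,7-dimethoxy-1,3-benzodioxol-4-yl)ethenyl]-2,3-dimethoxy-1,4-benzoquinone | COC1=C(OC)C(=O)C(/C=C/c2cc(OC)c(OC)c3OCOc23)=CC1=O | intermediate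
12 | 2-[(E)-2-(6,7-dimethoxy-1,3-benzodioxol-4-yl)ethenyl]-5,6-dimethoxybenzene-1,4-diol (not isolated) | COc1c(O)cc(/C=C/c2cc(OC)c(OC)c3OCOc23)c(O)c1OC | intermediate
13 | 2-[(E)-2-(6,7-dimethoxy-1,3-benzodioxol-4-yl)ethenyl]-5,6-dimethoxy-1,4-phenylene diacetate | COc1c(OC(C)=O)cc(/C=C/c2cc(OC)c(OC)c3OCOc23)c(OC(C)=O)c1OC | intermediate
14 | 2-[(E)-2-[2-(chloromethoxy)-3-(dichloroboranyloxy)-4,5-dimethoxyphenyl]ethenyl]-5,6-dimethoxy-1,4-phenylene diacetate (not isolated) | COc1c(OC(C)=O)cc(/C=C/c2cc(OC)c(OC)c(OB(Cl)Cl)c2OCCl)c(OC(C)=O)c1OC | intermediate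
15 | 2-[4-chloro-8-(dichloroboranyloxy)-6,7-dimethoxy-3,4-dihydro-2H-chromen-3-yl]-5,6-dimethoxy-1,4-phenylene diacetate (racemic, both diastereomers, not isolated) | COc1cc2C(Cl)C(c3cc(OC(C)=O)c(OC)c(OC)c3OC(C)=O)COc2c(OB(Cl)Cl)c1OC | intermediate
16 | 2-(8-hydroxy-6,7-dimethoxy-2H-chromen-3-yl)-5,6-dimethoxy-1,4-phenylene diacetate | COc1cc2C=C(c3cc(OC(C)=O)c(OC)c(OC)c3OC(C)=O)COc2c(O)c1OC | intermediate
17 | 2-[(3S)-8-hydroxy-6,7-dimethoxy-3,4-dihydro-2H-chromen-3-yl]-5,6-dimethoxy-1,4-phenylene diacetate | COc1cc2C[C@@H](c3cc(OC(C)=O)c(OC)c(OC)c3OC(C)=O)COc2c(O)c1OC | intermediate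
18 | 2-[(3S)-8-hydroxy-6,7-dimethoxy-3,4-dihydro-2H-chromen-3-yl]-5,6-dimethoxybenzene-1,4-diol (not isolated) | COc1cc2C[C@@H](c3cc(O)c(OC)c(OC)c3O)COc2c(O)c1OC | intermediate
19 | 5-[(3S)-8-hydroxy-6,7-dimethoxy-3,4-dihydro-2H-chromen-3-yl]-2,3-dimethoxy-1,4-benzoquinone (CNP0269725.1) | COC1=C(OC)C(=O)C([C@H]2COc3c(cc(OC)c(OC)c3O)C2)=CC1=O | target

**Count and risks**
Total step count: 11. Longest linear sequence: 11 (steps 1 to 11 from compound 1; compound 8 is a purchased starting material that enters at step 6).

The three steps most likely to fail: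

1. Step 9 (Proposed new method). The ionisation may stall at the chloromethyl ether stage. The acetal may instead open at the other C–O bond, so that the methylene is simply lost on work-up. The O8-bound boron may go on to cleave the neighbouring 7-methoxy group. The acid-sensitive 2H-chromene may oligomerise or disproportionate before the quench. Fallback with known chemistry, setting out from 13 and coming back at 16: Vilsmeier–Haack formylation (POCl3, DMF, then aqueous NaOAc) at the nucleophilic alkene carbon C3 would give the (E)-2,3-diarylpropenal F1. The documented BCl3 cleavage of the methylenedioxy group (CH2Cl2, –78 to 0 °C, methanol quench) would give the catechol enal F2. Luche reduction (NaBH4, CeCl3, MeOH, –40 °C) would give the allylic alcohol F3. Pyridinium p-toluenesulfonate in CH2Cl2 would then close the ring by allylic etherification through the delocalised allyl/benzyl cation, which also equilibrates the alkene geometry; only O1 can reach C2 in a six-membered ring. In this fallback C2–C3 is made intermolecularly and the ring is closed at O1–C2.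

2. Step 10. Face discrimination may be poor on this hindered alkene with its ortho-acetoxy aryl group, and the free phenol may slow or poison the cationic iridium catalyst. Fallback, setting out from 16 and coming back at 17: hydrogenation over Pd/C (H2, 1 atm, EtOAc) would give the racemic isoflavan diacetate F4. Preparative supercritical-fluid chromatography on a polysaccharide chiral phase would then separate 17 from the (R)-enantiomer F5.

3. Step 7. Oxidation at the hindered para position may be slow, the radical oxidant may attack the electron-rich alkene, and the styryl quinone may dimerise by cycloaddition before it is reduced. Fallback, setting out from 10 and coming back at 12: Elbs persulfate oxidation (K2S2O8, aq. NaOH, 0 °C to rt) would give the potassium aryl sulfate F6, and its hydrolysis in warm dilute HCl would give hydroquinone 12 without passing through the quinone. 12 is then acetylated under the step 8 conditions, the zinc being superfluous.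

**Further compounds**
F1 | step 9 | (E)-2-(2,5-diacetoxy-3,4-dimethoxyphenyl)-3-(6,7-dimethoxy-1,3-benzodioxol-4-yl)prop-2-enal | O=C/C(=C/c1cc(OC)c(OC)c2OCOc12)c1cc(OC(C)=O)c(OC)c(OC)c1OC(C)=O
F2 | step 9 | (E)-2-(2,5-diacetoxy-3,4-dimethoxyphenyl)-3-(2,3-dihydroxy-4,5-dimethoxyphenyl)prop-2-enal | O=C/C(=C/c1cc(OC)c(OC)c(O)c1O)c1cc(OC(C)=O)c(OC)c(OC)c1OC(C)=O
F3 | step 9 | (E)-2-(2,5-diacetoxy-3,4-dimethoxyphenyl)-3-(2,3-dihydroxy-4,5-dimethoxyphenyl)prop-2-en-1-ol | OC/C(=C/c1cc(OC)c(OC)c(O)c1O)c1cc(OC(C)=O)c(OC)c(OC)c1OC(C)=O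
F4 | step 10 | racemic 2-(8-hydroxy-6,7-dimethoxy-3,4-dihydro-2H-chromen-3-yl)-5,6-dimethoxy-1,4-phenylene diacetate | COc1cc2CC(c3cc(OC(C)=O)c(OC)c(OC)c3OC(C)=O)COc2c(O)c1OC
F5 | step 10 | 2-[(3R)-8-hydroxy-6,7-dimethoxy-3,4-dihydro-2H-chromen-3-yl]-5,6-dimethoxy-1,4-phenylene diacetate | COc1cc2C[C@H](c3cc(OC(C)=O)c(OC)c(OC)c3OC(C)=O)COc2c(O)c1OC
F6 | step 7 | potassium 2-[(E)-2-(6,7-dimethoxy-1,3-benzodioxol-4-yl)ethenyl]-4-hydroxy-5,6-dimethoxyphenyl sulfate | COc1c(O)cc(/C=C/c2cc(OC)c(OC)c3OCOc23)c(OS(=O)(=O)[O-])c1OC.[K+]
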